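A one-step world has electrophile and nucleophile simply meeting one to one, but your flask has more steps than that.

    electrophile + nucleophile → acid set free + target (k1 = 5.10 × 10⁻⁶ /M/s)
    nucleophile + acid set free ⇌ protonated nucleophile, settled at all times (K2 = 1800 /M)
    nucleophile + protic impurity → quenched reagent (k3 = 8.29 × 10⁻⁵ /M/s)
    nucleophile + acid set free ⇌ idle adduct, settled at all times (K4 = 0.15 /M)
    acid set free + scavenger → scavenged by-product (k5 = 6.30 × 10⁻⁵ /M/s)

electrophile 1.0 M; nucleophile 3.00 equiv; protic impurity 0.100 M; scavenger 0.300 equiv; time 10 d

1. part of the electrophile that has reacted at 10 d
2. share of free nucleophile in free nucleophile and protonated nucleophile together, at 10 d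

- amounts and yields of acid set free count idle adduct too
- run time (flask): 10 d

First, what does the acid set free cost you? Against each free acid, the balance at the charge holds 5400 protonated nucleophile and 0.45 idle adduct, so nearly all of it takes a second nucleophile, and each electrophile reacted costs two. The scavenger gives little back: free acid has a half-life of 0.42 d, but so little of the acid is free that, even with the free nucleophile down to the spare reckoned next, the bound acid has a half-life by this route of about 688 d, far beyond 10 d.

Second, is there enough nucleophile? In fractions of the electrophile charge, take off the impurity, whose half-life against the charged nucleophile is 0.774 h, then take off two for the electrophile. The spare s is 0.900, and because it is above zero, the electrophile is the limiting reagent.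

Last, how far does it get in the time? Let f be the fraction of electrophile left, so that free nucleophile is s + 2f. At the start that is s + 2. At the end it stands near s, and the electrophile falls pseudo-first-order with the tail time τ, one over the first rate constant, the electrophile charge and the spare: 2.52 d. Integrating joins both ends: f = s / ((s + 2) exp(t/τ) − 2). That leaves 0.596%, so c is 99.4%, and fr, as (s + 2f) / (s + 1 + f), is 47.8%.

The forecast says 99.4% and 48.2%, holding that “each acid released ties up a second nucleophile”.

The simulation gives 99.4% and 48.3%. In this flask 10 d is 3.97 tail times, and 0.587% of the electrophile remains. The neighbour with 0.25 M of electrophile and the same equivalents of nucleophile carries 0.400 equiv of impurity, its spare is 0.600, its tail time of 15.1 d is longer than the run, and it ends with 19.6% of its electrophile left.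

Its constants are assumed; the result is computed.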